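The target ring is a cyclohex-2-ene-1,4-dione: carbonyls at C1 and C4 flank the C5=C6 double bond, C3 is a methylene, and C2, between C1 and C3, is the quaternary stereocentre. Since both oxygenated carbons are the allylic ends of C5=C6, the ring is cut at C1–C2 and C3–C4 into a butadiene oxygenated at both termini and a C2=C3 alkene. One oxazaborolidinium-catalysed Diels–Alder reaction makes both bonds, closes the carbocycle and fixes C2. The dienophile is a 2-methylene aldehyde already carrying the complete C20 side chain with its anti-diol as a bis-TBS ether; the diene is (1E,3E)-1,4-bis(triethylsilyloxy)butadiene.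

Key step: step 10

Assumption: adduct 17 is drawn as the all-cis (endo-formyl) diastereomer; an exo-formyl or trans-disilyloxy diastereomer would carry the same quaternary configuration and converge on the same enedione in step 15.

Conventions: R¹ = (2E,6E,10E,12S,13R)-12,13-bis(tert-butyldimethylsilyloxy)-3,7,11,15-tetramethylhexadeca-2,6,10,14-tetraen-1-yl. In the names of 17–25 and F1–F5 the cyclohex-3-ene ring is numbered from the quaternary carbon (C1). TBS = tert-butyldimethylsilyl, TES = triethylsilyl, Ipc = isopinocampheyl.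

Step 1
Reactants: 1 (2E,6E)-farnesyl bromide; 2 tert-butyl acetate
Product: 4 tert-butyl (4E,8E)-5,9,13-trimethyltetradeca-4,8,12-trienoate, via lithium enolate 3 (not isolated)
Conditions: 2, LiN(iPr)2 (commercial solution), THF, −78 °C; then 1, DMPU, −78 → 0 °C
Reagents that add atoms: none
Why: SN2 alkylation of the lithium ester enolate at the primary allylic bromide should join the acetate carbon to C1 of the chain without touching the alkene geometries, the bulky tert-butyl ester suppressing Claisen self-condensation.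

Step 2
Reactants: 4 tert-butyl (4E,8E)-5,9,13-trimethyltetradeca-4,8,12-trienoate
Product: 5 tert-butyl (4E,8E,12E)-14-hydroxy-5,9,13-trimethyltetradeca-4,8,12-trienoate
Conditions: SeO2 (cat.), t-BuOOH, salicylic acid (cat.), CH2Cl2, 0 °C → rt, stopped at partial conversion
Reagents that add atoms: selenium dioxide, O=[Se]=O (oxygen carrier, catalytic); tert-butyl hydroperoxide, CC(C)(C)OO (stoichiometric oxygen source)
Why: Riley allylic oxidation (ene reaction, then [2,3]-sigmatropic shift of the allylseleninic acid) should attack the most electron-rich and least hindered terminal isopropylidene at its (E)-methyl group and so give the (12E)-allylic alcohol, any over-oxidised enal being the product of step 3.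

Step 3
Reactants: 5 tert-butyl (4E,8E,12E)-14-hydroxy-5,9,13-trimethyltetradeca-4,8,12-trienoate
Product: 6 tert-butyl (4E,8E,12E)-5,9,13-trimethyl-14-oxotetradeca-4,8,12-trienoate
Conditions: Dess–Martin periodinane, CH2Cl2, 0 °C → rt
Reagents that add atoms: none
Why: Periodinane oxidation of a primary allylic alcohol to the enal is neutral and should leave the (12E) geometry and the tert-butyl ester untouched.

Step 4
Reactants: 6 tert-butyl (4E,8E,12E)-5,9,13-trimethyl-14-oxotetradeca-4,8,12-trienoate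
Product: 8 tert-butyl (4E,8E,12E,14S,15R)-14,15-dihydroxy-5,9,13-trimethylheptadeca-4,8,12,16-tetraenoate, via borinate 7 (not isolated)
Conditions: (+)-Ipc2BH [from (1S,5S)-α-pinene], allenylboronic acid pinacol ester, THF, 0 → 25 °C; then 6, −78 °C; NaOH, H2O2, 0 °C → rt
Reagents that add atoms: allenylboronic acid pinacol ester, C=C=CB1OC(C)(C)C(C)(C)O1 (C15–C17); hydrogen peroxide, OO (oxygen on C15)
Why: Reagent-controlled allylboration with an (E)-γ-borylallyl-diisopinocampheylborane proceeds through a closed chair-like six-membered transition state in which the (E)-geometry gives the anti relationship and the Ipc groups derived from (−)-α-pinene direct attack to the Re face of the aldehyde (14S), and oxidation of the C–B bond with retention should then give the (14S,15R)-diol.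

Step 5
Reactants: 8 tert-butyl (4E,8E,12E,14S,15R)-14,15-dihydroxy-5,9,13-trimethylheptadeca-4,8,12,16-tetraenoate
Product: 9 tert-butyl (4E,8E,12E,14S,15R)-14,15-dihydroxy-5,9,13,17-tetramethyloctadeca-4,8,12,16-tetraenoate
Conditions: 2-methyl-2-butene (large excess), second-generation Hoveyda–Grubbs catalyst RuCl2(H2IMes)(=CH-C6H4-2-OiPr) (5 mol%), CH2Cl2, 35 °C
Reagents that add atoms: 2-methyl-2-butene, CC=C(C)C
Why: Olefin cross-metathesis should engage only the monosubstituted vinyl group, which initiates far faster than the trisubstituted chain alkenes, and the excess of 2-methyl-2-butene turns it into the isobutenyl terminus with loss of propene and without touching a stereocentre.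

Step 6
Reactants: 9 tert-butyl (4E,8E,12E,14S,15R)-14,15-dihydroxy-5,9,13,17-tetramethyloctadeca-4,8,12,16-tetraenoate
Product: 10 tert-butyl (4E,8E,12E,14S,15R)-14,15-bis(tert-butyldimethylsilyloxy)-5,9,13,17-tetramethyloctadeca-4,8,12,16-tetraenoate
Conditions: t-BuMe2SiOTf, 2,6-lutidine, CH2Cl2, −78 → 0 °C
Reagents that add atoms: tert-butyldimethylsilyl triflate, CC(C)(C)[Si](C)(C)OS(=O)(=O)C(F)(F)F
Why: O-Silylation with the silyl triflate and a hindered base is fast enough to protect both secondary allylic hydroxyls of the vicinal diol with retention at carbon.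

Step 7
Reactants: 10 tert-butyl (4E,8E,12E,14S,15R)-14,15-bis(tert-butyldimethylsilyloxy)-5,9,13,17-tetramethyloctadeca-4,8,12,16-tetraenoate
Product: 12 (4E,8E,12E,14S,15R)-14,15-bis(tert-butyldimethylsilyloxy)-5,9,13,17-tetramethyloctadeca-4,8,12,16-tetraenal, via aluminium hemiacetal 11 (not isolated)
Conditions: iBu2AlH (1.1 equiv), CH2Cl2, −78 °C; MeOH, then aq. potassium sodium tartrate (KNaC4H4O6)
Reagents that add atoms: none
Why: Partial hydride reduction of the ester stops at the aldehyde level because the tetrahedral aluminium hemiacetal of the bulky tert-butyl ester is stable at −78 °C and collapses only on work-up.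

Step 8
Reactants: 12 (4E,8E,12E,14S,15R)-14,15-bis(tert-butyldimethylsilyloxy)-5,9,13,17-tetramethyloctadeca-4,8,12,16-tetraenal
Product: 13 (4E,8E,12E,14S,15R)-14,15-bis(tert-butyldimethylsilyloxy)-5,9,13,17-tetramethyl-2-methylideneoctadeca-4,8,12,16-tetraenal
Conditions: aq. CH2O, pyrrolidine (10 mol%), EtCO2H (10 mol%), i-PrOH, 45 °C; used promptly
Reagents that add atoms: formaldehyde, C=O
Why: Amine-catalysed α-methylenation (enamine Mannich condensation with formaldehyde followed by β-elimination of the amine) is general for linear aldehydes and mild enough for the silyl ethers and the skipped diene.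

Step 9
Reactants: 14 (1E,3E)-buta-1,3-diene-1,4-diyl diacetate
Product: 16 (1E,3E)-1,4-bis(triethylsilyloxy)buta-1,3-diene, via dilithium dienediolate 15 (not isolated)
Conditions: MeLi (4.1 equiv), DME, −78 → 0 °C; Et3SiCl (4.4 equiv), −78 °C → rt; pentane, filtration, bulb-to-bulb distillation
Reagents that add atoms: chlorotriethylsilane, CC[Si](Cl)(CC)CC
Why: Cleavage of enol acetates by methyllithium (a second equivalent traps the acetone) unmasks the lithium enolates with retention of the (E)-geometry, and O-silylation by the hard silyl chloride should give the geometrically defined bis(silyl enol ether), which enolisation of the dialdehyde would not guarantee.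

Step 10
Reactants: 13 (4E,8E,12E,14S,15R)-14,15-bis(tert-butyldimethylsilyloxy)-5,9,13,17-tetramethyl-2-methylideneoctadeca-4,8,12,16-tetraenal; 16 (1E,3E)-1,4-bis(triethylsilyloxy)buta-1,3-diene
Product: 17 (1S,2R,5R)-1-R¹-2,5-bis(triethylsilyloxy)cyclohex-3-ene-1-carbaldehyde
Conditions: (S)-3,3-diphenyl-1-(2-methylphenyl)tetrahydro-1H,3H-pyrrolo[1,2-c][1,3,2]oxazaborole (20 mol%), HNTf2 (16 mol%), CH2Cl2, −78 °C; 16 (2.5 equiv) added slowly; Et3N quench
Reagents that add atoms: none
Why: The N-protonated oxazaborolidine acts as a one-point Lewis acid for the aldehyde oxygen of 13 (aided by a formyl C–H···O contact to the ring oxygen), which lowers the LUMO of the enal so that the electron-rich diene 16 adds across its C=CH2 bond in a concerted but asynchronous normal-demand [4+2] process. The nearest established reaction type is the cationic-oxazaborolidine-catalysed Diels–Alder addition of 2-alkyl- and 2-haloacroleins to simple and 1-oxygenated dienes, which delivers formyl-substituted quaternary carbons. The cyclohexene is closed by intermolecular 4π+2π annulation, the bonds C1–C2 and C3–C4 (target numbering) being made in the same event. The quaternary carbon is controlled by the catalyst alone: the s-trans enal lies over a C-phenyl group of the (S)-catalyst, which blocks one face, so that the diene should add to the Si face of C2 of 13 (sense assigned by analogy with 2-methylacrolein); the two silyloxy carbons come out cis to each other through suprafacial addition to the (E,E)-diene, and their relation to the formyl group depends on the endo/exo preference, which does not matter because both are oxidised in step 15. The reaction needs only this enantiofacial selectivity, secured by the lone aldehyde as the single binding site, by the 2-substituent that keeps the enal s-trans, and by the twofold symmetry of 16, which removes any regiochemical issue.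

Step 11
Reactants: 17 (1S,2R,5R)-1-R¹-2,5-bis(triethylsilyloxy)cyclohex-3-ene-1-carbaldehyde
Product: 18 (1R,2R,5R)-1-ethenyl-1-R¹-2,5-bis(triethylsilyloxy)cyclohex-3-ene
Conditions: Ph3PCH3Br, KOtBu, THF, 0 °C → rt
Reagents that add atoms: methyltriphenylphosphonium bromide, C[P+](c1ccccc1)(c1ccccc1)c1ccccc1.[Br-]
Why: Wittig methylenation works well on hindered, non-enolisable aldehydes and avoids the acid-labile enol ether that a methoxymethylene homologation would need to hydrolyse in the presence of the TES ethers.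

Step 12
Reactants: 18 (1R,2R,5R)-1-ethenyl-1-R¹-2,5-bis(triethylsilyloxy)cyclohex-3-ene
Product: 20 2-[(1S,2R,5R)-1-R¹-2,5-bis(triethylsilyloxy)cyclohex-3-en-1-yl]ethan-1-ol, via alkylborane 19 (not isolated)
Conditions: 9-BBN, THF, 0 °C → rt; NaBO3·4H2O, H2O, rt
Reagents that add atoms: sodium perborate (NaBO3·4H2O), [Na+].[Na+].O[B-]1(O)OO[B-](O)(O)OO1 (hydroxyl oxygen)
Why: Hydroboration–oxidation with 9-BBN discriminates the monosubstituted vinyl group from the trisubstituted chain alkenes and the flanked ring alkene by orders of magnitude, places boron on the terminal carbon, and mild perborate oxidation should give the primary alcohol with the silyl ethers intact.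

Step 13
Reactants: 20 2-[(1S,2R,5R)-1-R¹-2,5-bis(triethylsilyloxy)cyclohex-3-en-1-yl]ethan-1-ol
Product: 22 2-[(1R,2R,5R)-1-R¹-2,5-bis(triethylsilyloxy)cyclohex-3-en-1-yl]acetic acid, via aldehyde 21 (not isolated)
Conditions: TEMPO (cat.), PhI(OAc)2, MeCN/pH 7 buffer, rt
Reagents that add atoms: water, O (second carboxyl oxygen)
Why: Oxoammonium-mediated oxidation takes the unhindered primary alcohol to the aldehyde and, through its hydrate, to the acid, while alkenes and silyl ethers are inert to this oxidant.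

Step 14
Reactants: 22 2-[(1R,2R,5R)-1-R¹-2,5-bis(triethylsilyloxy)cyclohex-3-en-1-yl]acetic acid
Product: 23 methyl 2-[(1R,2R,5R)-1-R¹-2,5-bis(triethylsilyloxy)cyclohex-3-en-1-yl]acetate
Conditions: Me3SiCHN2, toluene/MeOH, 0 °C
Reagents that add atoms: (trimethylsilyl)diazomethane, C[Si](C)(C)C=[N+]=[N-] (methyl carbon)
Why: O-Methylation of the carboxylic acid by the diazoalkane is fast and neutral, so the silyl ethers and the ring alkene should be unaffected.

Step 15
Reactants: 23 methyl 2-[(1R,2R,5R)-1-R¹-2,5-bis(triethylsilyloxy)cyclohex-3-en-1-yl]acetate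
Product: 25 methyl 2-[(1R)-1-R¹-2,5-dioxocyclohex-3-en-1-yl]acetate, via diol ester 24 (not isolated)
Conditions: IBX (6 equiv), DMSO, 25 °C
Reagents that add atoms: none
Why: IBX-mediated oxidative desilylation cleaves triethylsilyl ethers in DMSO while tert-butyldimethylsilyl ethers persist, and excess reagent oxidises the liberated allylic alcohols in the same flask, so that a free hydroxyl at C1 is not left next to the methyl ester long enough to lactonise and both carbinol stereocentres are erased.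

Step 16
Reactants: 25 methyl 2-[(1R)-1-R¹-2,5-dioxocyclohex-3-en-1-yl]acetate
Product: 26 methyl 2-[(1R)-1-[(2E,6E,10E,12S,13R)-12,13-dihydroxy-3,7,11,15-tetramethylhexadeca-2,6,10,14-tetraen-1-yl]-2,5-dioxocyclohex-3-en-1-yl]acetate (CNP0122011.2)
Conditions: HF·pyridine, pyridine, THF, 0 → 25 °C
Reagents that add atoms: none
Why: Fluoride-assisted Si–O cleavage under buffered, weakly acidic conditions should free the anti-diol without enolising the enedione, hydrolysing the methyl ester or touching a stereocentre.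

Compound list

1 | (2E,6E)-farnesyl bromide [(2E,6E)-1-bromo-3,7,11-trimethyldodeca-2,6,10-triene] | CC(C)=CCC/C(C)=C/CC/C(C)=C/CBr | starting material
2 | tert-butyl acetate | CC(=O)OC(C)(C)C | starting material
3 | lithium enolate of tert-butyl acetate (lithium 1-tert-butoxyethen-1-olate) | [Li]OC(=C)OC(C)(C)C | intermediate
4 | tert-butyl (4E,8E)-5,9,13-trimethyltetradeca-4,8,12-trienoate | CC(C)=CCC/C(C)=C/CC/C(C)=C/CCC(=O)OC(C)(C)C | intermediate
5 | tert-butyl (4E,8E,12E)-14-hydroxy-5,9,13-trimethyltetradeca-4,8,12-trienoate | OC/C(C)=C/CC/C(C)=C/CC/C(C)=C/CCC(=O)OC(C)(C)C | intermediate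
6 | tert-butyl (4E,8E,12E)-5,9,13-trimethyl-14-oxotetradeca-4,8,12-trienoate | O=C/C(C)=C/CC/C(C)=C/CC/C(C)=C/CCC(=O)OC(C)(C)C | intermediate
7 | tert-butyl (4E,8E,12E,14R,15R)-14-[bis(isopinocampheyl)boranyloxy]-5,9,13-trimethyl-15-(4,4,5,5-tetramethyl-1,3,2-dioxaborolan-2-yl)heptadeca-4,8,12,16-tetraenoate (O-borinate and C-boronate anti) | CC(C)(C)OC(=O)CC/C=C(\C)CC/C=C(\C)CC/C=C(\C)[C@H](OB([C@H]1C[C@H]2C[C@@H]([C@@H]1C)C2(C)C)[C@H]1C[C@H]2C[C@@H]([C@@H]1C)C2(C)C)[C@H](B1OC(C)(C)C(C)(C)O1)C=C | intermediate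
8 | tert-butyl (4E,8E,12E,14S,15R)-14,15-dihydroxy-5,9,13-trimethylheptadeca-4,8,12,16-tetraenoate | CC(C)(C)OC(=O)CC/C=C(\C)CC/C=C(\C)CC/C=C(\C)[C@H](O)[C@H](O)C=C | intermediate
9 | tert-butyl (4E,8E,12E,14S,15R)-14,15-dihydroxy-5,9,13,17-tetramethyloctadeca-4,8,12,16-tetraenoate | CC(C)(C)OC(=O)CC/C=C(\C)CC/C=C(\C)CC/C=C(\C)[C@H](O)[C@H](O)C=C(C)C | intermediate
10 | tert-butyl (4E,8E,12E,14S,15R)-14,15-bis(tert-butyldimethylsilyloxy)-5,9,13,17-tetramethyloctadeca-4,8,12,16-tetraenoate | CC(C)(C)OC(=O)CC/C=C(\C)CC/C=C(\C)CC/C=C(\C)[C@H](O[Si](C)(C)C(C)(C)C)[C@H](O[Si](C)(C)C(C)(C)C)C=C(C)C | intermediate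
11 | diisobutylaluminium tert-butyl hemiacetal of 12 (tetrahedral reduction intermediate of 10) | CC(C)C[Al](CC(C)C)OC(OC(C)(C)C)CC/C=C(\C)CC/C=C(\C)CC/C=C(\C)[C@H](O[Si](C)(C)C(C)(C)C)[C@H](O[Si](C)(C)C(C)(C)C)C=C(C)C | intermediate
12 | (4E,8E,12E,14S,15R)-14,15-bis(tert-butyldimethylsilyloxy)-5,9,13,17-tetramethyloctadeca-4,8,12,16-tetraenal | O=CCC/C=C(\C)CC/C=C(\C)CC/C=C(\C)[C@H](O[Si](C)(C)C(C)(C)C)[C@H](O[Si](C)(C)C(C)(C)C)C=C(C)C | intermediate
13 | (4E,8E,12E,14S,15R)-14,15-bis(tert-butyldimethylsilyloxy)-5,9,13,17-tetramethyl-2-methylideneoctadeca-4,8,12,16-tetraenal | O=CC(=C)C/C=C(\C)CC/C=C(\C)CC/C=C(\C)[C@H](O[Si](C)(C)C(C)(C)C)[C@H](O[Si](C)(C)C(C)(C)C)C=C(C)C | intermediate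
14 | (1E,3E)-buta-1,3-diene-1,4-diyl diacetate | CC(=O)O/C=C/C=C/OC(C)=O | starting material
15 | dilithium (1E,3E)-buta-1,3-diene-1,4-diolate | [Li]O/C=C/C=C/O[Li] | intermediate
16 | (1E,3E)-1,4-bis(triethylsilyloxy)buta-1,3-diene | CC[Si](CC)(CC)O/C=C/C=C/O[Si](CC)(CC)CC | intermediate
17 | (1S,2R,5R)-1-R¹-2,5-bis(triethylsilyloxy)cyclohex-3-ene-1-carbaldehyde (CHO and both silyloxy groups cis) | O=C[C@@]1(C/C=C(\C)CC/C=C(\C)CC/C=C(\C)[C@H](O[Si](C)(C)C(C)(C)C)[C@H](O[Si](C)(C)C(C)(C)C)C=C(C)C)C[C@@H](O[Si](CC)(CC)CC)C=C[C@H]1O[Si](CC)(CC)CC | intermediate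
18 | (1R,2R,5R)-1-ethenyl-1-R¹-2,5-bis(triethylsilyloxy)cyclohex-3-ene | C=C[C@@]1(C/C=C(\C)CC/C=C(\C)CC/C=C(\C)[C@H](O[Si](C)(C)C(C)(C)C)[C@H](O[Si](C)(C)C(C)(C)C)C=C(C)C)C[C@@H](O[Si](CC)(CC)CC)C=C[C@H]1O[Si](CC)(CC)CC | intermediate
19 | B-alkyl-9-borabicyclo[3.3.1]nonane of 18 (boron on the terminal carbon of the former vinyl group) | C1CC2CCCC(C1)B2CC[C@@]3(C/C=C(\C)CC/C=C(\C)CC/C=C(\C)[C@H](O[Si](C)(C)C(C)(C)C)[C@H](O[Si](C)(C)C(C)(C)C)C=C(C)C)C[C@@H](O[Si](CC)(CC)CC)C=C[C@H]3O[Si](CC)(CC)CC | intermediate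
20 | 2-[(1S,2R,5R)-1-R¹-2,5-bis(triethylsilyloxy)cyclohex-3-en-1-yl]ethan-1-ol | OCC[C@@]1(C/C=C(\C)CC/C=C(\C)CC/C=C(\C)[C@H](O[Si](C)(C)C(C)(C)C)[C@H](O[Si](C)(C)C(C)(C)C)C=C(C)C)C[C@@H](O[Si](CC)(CC)CC)C=C[C@H]1O[Si](CC)(CC)CC | intermediate
21 | 2-[(1R,2R,5R)-1-R¹-2,5-bis(triethylsilyloxy)cyclohex-3-en-1-yl]acetaldehyde | O=CC[C@@]1(C/C=C(\C)CC/C=C(\C)CC/C=C(\C)[C@H](O[Si](C)(C)C(C)(C)C)[C@H](O[Si](C)(C)C(C)(C)C)C=C(C)C)C[C@@H](O[Si](CC)(CC)CC)C=C[C@H]1O[Si](CC)(CC)CC | intermediate
22 | 2-[(1R,2R,5R)-1-R¹-2,5-bis(triethylsilyloxy)cyclohex-3-en-1-yl]acetic acid | OC(=O)C[C@@]1(C/C=C(\C)CC/C=C(\C)CC/C=C(\C)[C@H](O[Si](C)(C)C(C)(C)C)[C@H](O[Si](C)(C)C(C)(C)C)C=C(C)C)C[C@@H](O[Si](CC)(CC)CC)C=C[C@H]1O[Si](CC)(CC)CC | intermediate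
23 | methyl 2-[(1R,2R,5R)-1-R¹-2,5-bis(triethylsilyloxy)cyclohex-3-en-1-yl]acetate | COC(=O)C[C@@]1(C/C=C(\C)CC/C=C(\C)CC/C=C(\C)[C@H](O[Si](C)(C)C(C)(C)C)[C@H](O[Si](C)(C)C(C)(C)C)C=C(C)C)C[C@@H](O[Si](CC)(CC)CC)C=C[C@H]1O[Si](CC)(CC)CC | intermediate
24 | methyl 2-[(1R,2R,5R)-1-R¹-2,5-dihydroxycyclohex-3-en-1-yl]acetate | COC(=O)C[C@@]1(C/C=C(\C)CC/C=C(\C)CC/C=C(\C)[C@H](O[Si](C)(C)C(C)(C)C)[C@H](O[Si](C)(C)C(C)(C)C)C=C(C)C)C[C@@H](O)C=C[C@H]1O | intermediate
25 | methyl 2-[(1R)-1-R¹-2,5-dioxocyclohex-3-en-1-yl]acetate | COC(=O)C[C@@]1(C/C=C(\C)CC/C=C(\C)CC/C=C(\C)[C@H](O[Si](C)(C)C(C)(C)C)[C@H](O[Si](C)(C)C(C)(C)C)C=C(C)C)CC(=O)C=CC1=O | intermediate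
26 | methyl 2-[(1R)-1-[(2E,6E,10E,12S,13R)-12,13-dihydroxy-3,7,11,15-tetramethylhexadeca-2,6,10,14-tetraen-1-yl]-2,5-dioxocyclohex-3-en-1-yl]acetate | COC(=O)C[C@@]1(C/C=C(\C)CC/C=C(\C)CC/C=C(\C)[C@H](O)[C@H](O)C=C(C)C)CC(=O)C=CC1=O | target

Total step count: 16. Longest linear sequence: 15 steps (steps 1–8, then 10–16); step 9 is the one-step side branch to the diene.

Steps most likely to fail

Step 10. The strongly acidic catalyst may protodesilylate or oligomerise the bis(silyl enol ether), or the diene may add as an enol ether to the enal without closing the ring. The facial discrimination may also be too low, or opposite to the sense assigned by analogy, and diastereomers at the quaternary carbon would be hard to separate because the chain stereocentres are remote. The fallback changes the diene class instead of the conditions and sets out from 13 and 14. The acid-stable bis(enol acetate) 14 is used directly as the diene under the same oxazaborolidinium salt at −40 → −20 °C; cycloadditions of this diene to acrylic dienophiles are long established, though they are usually run hot. This should give (1S,2R,5R)-2,5-diacetoxy-1-R¹-cyclohex-3-ene-1-carbaldehyde F1. Methylenation (Ph3PCH3Br, KOtBu, THF, −78 → 0 °C) would give (1R,2R,5R)-1-ethenyl-1-R¹-cyclohex-3-ene-2,5-diyl diacetate F2. Methanolysis (K2CO3, MeOH, 0 °C) would give (1R,2R,5R)-1-ethenyl-1-R¹-cyclohex-3-ene-2,5-diol F3, and silylation (Et3SiOTf, 2,6-lutidine) rejoins the route at 18. A reversed facial sense alone would be met with the catalyst made from (R)-diphenylprolinol.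

Step 15. Cleavage of the silyl ether at C1, which sits next to the quaternary carbon, may be slow, so that partly oxidised material accumulates and a free C1 hydroxyl lactonises onto the methyl ester. The fallback moves the unmasking to the carboxylate stage, where lactonisation is not possible under basic conditions, and sets out from 22. Bu4NF (THF, 0 °C) should remove both TES ethers and give 2-[(1R,2R,5R)-1-R¹-2,5-dihydroxycyclohex-3-en-1-yl]acetic acid F4, kept as its tetrabutylammonium salt. Dess–Martin periodinane with NaHCO3 should then give 2-[(1R)-1-R¹-2,5-dioxocyclohex-3-en-1-yl]acetic acid F5. Brief esterification (Me3SiCHN2, MeOH, 0 °C, or MeI/KHCO3 in DMF) rejoins the route at 25.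

Step 9. The double acyl cleavage may stop halfway, the dienediolate may be silylated on carbon or oxidised by adventitious air, and the dienol ether may hydrolyse during isolation. The fallback builds the diene by enolisation instead of enol-ester cleavage; it sets out from no compound of the route but from commercial 2,5-dimethoxytetrahydrofuran F6 and comes back at 16. Hydrolysis in water at 90 °C with removal of methanol should give butanedial F7, and double enol silylation (Et3SiOTf, Et3N, Et2O, 0 °C) should give 16 as a mixture of geometric isomers. The mixture would be used in excess in step 10, since the (1E,3E) isomer is expected to cycloadd fastest and every adduct converges on 25 in step 15.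

Further compounds

F1 | step 10 | (1S,2R,5R)-2,5-diacetoxy-1-R¹-cyclohex-3-ene-1-carbaldehyde | O=C[C@@]1(C/C=C(\C)CC/C=C(\C)CC/C=C(\C)[C@H](O[Si](C)(C)C(C)(C)C)[C@H](O[Si](C)(C)C(C)(C)C)C=C(C)C)C[C@@H](OC(C)=O)C=C[C@H]1OC(C)=O
F2 | step 10 | (1R,2R,5R)-1-ethenyl-1-R¹-cyclohex-3-ene-2,5-diyl diacetate | C=C[C@@]1(C/C=C(\C)CC/C=C(\C)CC/C=C(\C)[C@H](O[Si](C)(C)C(C)(C)C)[C@H](O[Si](C)(C)C(C)(C)C)C=C(C)C)C[C@@H](OC(C)=O)C=C[C@H]1OC(C)=O
F3 | step 10 | (1R,2R,5R)-1-ethenyl-1-R¹-cyclohex-3-ene-2,5-diol | C=C[C@@]1(C/C=C(\C)CC/C=C(\C)CC/C=C(\C)[C@H](O[Si](C)(C)C(C)(C)C)[C@H](O[Si](C)(C)C(C)(C)C)C=C(C)C)C[C@@H](O)C=C[C@H]1O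
F4 | step 15 | 2-[(1R,2R,5R)-1-R¹-2,5-dihydroxycyclohex-3-en-1-yl]acetic acid | OC(=O)C[C@@]1(C/C=C(\C)CC/C=C(\C)CC/C=C(\C)[C@H](O[Si](C)(C)C(C)(C)C)[C@H](O[Si](C)(C)C(C)(C)C)C=C(C)C)C[C@@H](O)C=C[C@H]1O
F5 | step 15 | 2-[(1R)-1-R¹-2,5-dioxocyclohex-3-en-1-yl]acetic acid | OC(=O)C[C@@]1(C/C=C(\C)CC/C=C(\C)CC/C=C(\C)[C@H](O[Si](C)(C)C(C)(C)C)[C@H](O[Si](C)(C)C(C)(C)C)C=C(C)C)CC(=O)C=CC1=O
F6 | step 9 | 2,5-dimethoxytetrahydrofuran | COC1CCC(OC)O1
F7 | step 9 | butanedial | O=CCCC=O
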